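## Retrosynthetic overview

1. The strategy rests on resorcinol ring E. Its adjacent carbons C4 and C3a (outer dihydrobenzofuran numbering) carry C3 of the central and C3 of the outer dihydrobenzofuran, and C7a, next to C3a, carries the outer furan oxygen.
2. Ring E is therefore introduced as 3,5-bis(benzyloxy)benzyne. It inserts into the C2–C(=O) bond of the triaryl 1,3-diketone 10 and forms both aryl–carbon bonds at once (10 + 16 → 19).
3. Right half, order of rings: first the central dihydrobenzofuran (dynamic kinetic reduction, acid closure). Then the outer one (ortho-debenzylation, 4-benzyloxybenzyl ether, diazo compound, Rh C–H insertion, C2 epimerisation), ending at bromide 28.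
4. Left half: dihydrobenzofuran by an asymmetric o-quinone methide/ammonium ylide [4+1] annulation, stilbene by Heck reaction, seven-membered ring by Shi epoxidation and Friedel–Crafts opening, ending at acid 45. Fragments 28 and 45 are joined at C1–aryl by Ni/photoredox decarboxylative arylation.
5. All phenols travel as benzyl ethers, so the last step is a neutral hydrogenolysis. A BBr3 demethylation would ionise the C6 carbinol and the 2-aryl-dihydrobenzofuran C–O bonds, which lie next to nucleophilic resorcinol rings.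

Key step: step 9

Assumption: the sense of induction given for the chiral catalysts and reagents of steps 10, 15, 22 and 24 follows their standard substrates. If a step shows the opposite sense, the (pseudo)enantiomeric catalyst or alkaloid (quinine for quinidine) is used with no other change.

Labels:
- Rings: A = 4-oxyphenyl on C7 of the core; B and C = resorcinol rings of the core; D = benzo ring of the central dihydrobenzofuran; E = linking resorcinol ring; F = 3,5-dioxyphenyl on outer C3; G = 4-oxyphenyl on outer C2; H = 4-oxyphenyl on central C2.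
- Core numbering is that of benzo[6,7]cyclohepta[1,2,3-cd][1]benzofuran: C1 next to O2, C6 carbinol, C7 aryl-bearing, C11b diaryl methine.

Handling: ketones 21, 22 and 24 are ortho-alkylbenzophenones and are kept from UV light, which would photoenolise C3. Hydroxy ketone 20 may rest as its six-membered lactol, which opens again under step 11.

## Route

Step 1
Reactants: 1 2-hydroxyphenylacetic acid
Product: 2 2-(5-bromo-2-hydroxyphenyl)acetic acid
Conditions: NBS (1.0 equiv), MeCN, 0 °C to rt
Reagents that add atoms: N-bromosuccinimide, O=C1CCC(=O)N1Br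
Why: Electrophilic aromatic bromination is directed para to the free phenol, which places bromine on the ring D carbon that later bonds to C1 of the core.

Step 2
Reactants: 2 2-(5-bromo-2-hydroxyphenyl)acetic acid
Product: 3 2-(5-bromo-2-hydroxyphenyl)-N-methoxy-N-methylacetamide
Conditions: MeNHOMe·HCl, EDC·HCl, Et3N, CH2Cl2, 0 °C to rt
Reagents that add atoms: N,O-dimethylhydroxylamine hydrochloride, CNOC.Cl
Why: Carbodiimide amide coupling gives the Weinreb amide, and any lactone formed by internal O-acylation is an activated aryl ester that the hydroxylamine opens to the same product.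

Step 3
Reactants: 3 Weinreb amide phenol
Product: 4 2-[5-bromo-2-(methoxymethoxy)phenyl]-N-methoxy-N-methylacetamide
Conditions: MOMCl, i-Pr2NEt, CH2Cl2, 0 °C to rt
Reagents that add atoms: chloromethyl methyl ether, COCCl
Why: Base-mediated O-alkylation (MOM ether formation) masks the phenol with a group that survives Grignard reagent, LiHMDS and fluoride and leaves under the acid of step 11.

Step 4
Reactants: 4 MOM-protected Weinreb amide; 5 1-(benzyloxy)-4-bromobenzene
Product: 7 1-[4-(benzyloxy)phenyl]-2-[5-bromo-2-(methoxymethoxy)phenyl]ethan-1-one, via aryl Grignard reagent 6 (not isolated)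
Conditions: 5, Mg, THF, reflux; then 4, THF, 0 °C; aqueous work-up
Reagents that add atoms: none
Why: Weinreb ketone synthesis, in which the chelated tetrahedral adduct stops the addition at the ketone stage and the aryl bromide of 4 does not exchange with the Grignard reagent at 0 °C.

Step 5
Reactants: 7 deoxybenzoin; 8 3,5-bis(benzyloxy)benzoic acid
Product: 10 1-[3,5-bis(benzyloxy)phenyl]-3-[4-(benzyloxy)phenyl]-2-[5-bromo-2-(methoxymethoxy)phenyl]propane-1,3-dione (enolisable methine), via acid chloride 9 (not isolated)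
Conditions: 8, (COCl)2, DMF (cat.), CH2Cl2, evaporate; 7, LiHMDS (2.1 equiv), toluene/THF, −78 °C, add 9, to 0 °C; dilute HCl
Reagents that add atoms: none
Why: Claisen-type C-acylation of the lithium enolate, in which the second equivalent of base removes the more acidic methine proton of 10 and draws the equilibrium to the C-acylated diketonate.

Step 6
Reactants: 11 3,5-bis(benzyloxy)phenol
Product: 12 3,5-bis(benzyloxy)-2-bromophenol
Conditions: NBS (1.0 equiv), CH2Cl2, −78 °C to rt
Reagents that add atoms: N-bromosuccinimide, O=C1CCC(=O)N1Br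
Why: Electrophilic bromination takes the position ortho to the hydroxyl group, because the para position is flanked by two benzyloxy groups.

Step 7
Reactants: 12 3,5-bis(benzyloxy)-2-bromophenol
Product: 13 [3,5-bis(benzyloxy)-2-bromophenoxy]trimethylsilane
Conditions: HMDS, THF, 70 °C
Reagents that add atoms: hexamethyldisilazane, C[Si](C)(C)N[Si](C)(C)C
Why: O-Silylation of the phenol with HMDS places silicon where it can migrate to carbon in the next step, with ammonia as the only by-product.

Step 8
Reactants: 13 silyl ether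
Product: 16 3,5-bis(benzyloxy)-2-(trimethylsilyl)phenyl trifluoromethanesulfonate, via aryllithium 14 (not isolated), via lithium phenolate 15 (not isolated)
Conditions: n-BuLi, THF, −78 °C; then Tf2O, −78 °C
Reagents that add atoms: trifluoromethanesulfonic anhydride, O=S(=O)(OS(=O)(=O)C(F)(F)F)C(F)(F)F
Why: Bromine–lithium exchange is followed by a retro-Brook 1,3-shift of silicon from oxygen to carbon, and the phenolate is trapped by triflic anhydride to give the ortho-silylaryl triflate.

Step 9
Reactants: 10 triaryl 1,3-diketone; 16 ortho-silylaryl triflate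
Product: 19 2-{3,5-bis(benzyloxy)-2-[3,5-bis(benzyloxy)benzoyl]phenyl}-1-[4-(benzyloxy)phenyl]-2-[5-bromo-2-(methoxymethoxy)phenyl]ethan-1-one (enolisable methine), via aryne 17 (not isolated), via benzocyclobutenoxide 18 (not isolated)
Conditions: 16 (1.3 equiv), CsF (3 equiv), MeCN, 80 °C
Reagents that add atoms: none
Why: Fluoride strips the silyl group of 16 to release aryne 17 and also generates the enolate of 10, whose central carbon adds to the aryne carbon meta to the flanking benzyloxy group, because the aryne is distorted towards that terminus and the charge then develops ortho to the inductively withdrawing oxygen. The aryl anion attacks the adjacent 3,5-bis(benzyloxy)benzoyl carbonyl (4-exo-trig) to give alkoxide 18, and strain-driven retro-aldol cleavage of its bond to the former enolate carbon releases the α,α-diaryl ketone enolate, which is protonated to 19. The closest known reaction type is the aryne acyl-alkylation, that is, σ-insertion of arynes into the C–C(=O) bond of β-ketoesters and 1,3-diketones. The four-membered ring of 18 is the only ring closed and it opens again, so the step forms the aryl–CH and aryl–C(=O) bonds without leaving a ring, and it fixes no stereocentre because the methine of 19 stays enolisable until step 10. Three selectivities are needed: aryne regiochemistry (secured by the C3 benzyloxy group), choice of acyl group (the carbonyl bearing two meta-alkoxy groups is more electrophilic than the one conjugated with a para-alkoxy donor) and C- over O-arylation (usual for soft β-dicarbonyl enolates).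

Step 10
Reactants: 19 ortho-aroyl α,α-diaryl ketone
Product: 20 (1S,2R)-2-{3,5-bis(benzyloxy)-2-[3,5-bis(benzyloxy)benzoyl]phenyl}-1-[4-(benzyloxy)phenyl]-2-[5-bromo-2-(methoxymethoxy)phenyl]ethan-1-ol
Conditions: (S,S)-Ts-DENEB (2 mol %), HCO2H/Et3N (1:5), DMF, 40 °C
Reagents that add atoms: none
Why: Proposed new method: the methine of 19 is flanked by a ketone and two aryl groups, so excess triethylamine should interconvert its enantiomers through the enolate faster than hydride transfer, while the (S,S)-Ru hydride reduces aryl ketones from the face that gives the (S)-carbinol and, by the Felkin–Anh preference for attack anti to the bulky 2-aroylaryl group, should take the (2R)-ketone faster, which sets C1 (S) and C2 (R) together; the di-ortho-substituted diaryl ketone is too hindered to compete; the closest known reaction type is the Noyori–Ikariya transfer hydrogenation with dynamic kinetic resolution of α-aryl ketones such as 2-aryl-1-tetralones and isoflavanones, which has not been shown on acyclic 1,2,2-triarylethanones.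

Step 11
Reactants: 20 (1S,2R)-alcohol
Product: 21 {2,4-bis(benzyloxy)-6-[(2R,3R)-2-[4-(benzyloxy)phenyl]-5-bromo-2,3-dihydro-1-benzofuran-3-yl]phenyl}[3,5-bis(benzyloxy)phenyl]methanone
Conditions: HCl (0.5 M in MeOH), CH2Cl2, 0 °C to rt, dark
Reagents that add atoms: none
Why: SN1 etherification, in which acid ionises the 4-benzyloxybenzylic alcohol to a para-quinone-methide-like cation that is captured in a five-membered closure by the ortho oxygen (as the freed phenol or as the MOM ether, which then gives its acetal carbon to methanol) on the face anti to the C3 aryl group, so that the untouched C3 (R) dictates C2 (R) and the trans ring, and internal capture should outrun proton loss from C3.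

Step 12
Reactants: 21 central dihydrobenzofuran ketone
Product: 22 {4-(benzyloxy)-2-hydroxy-6-[(2R,3R)-2-[4-(benzyloxy)phenyl]-5-bromo-2,3-dihydro-1-benzofuran-3-yl]phenyl}[3,5-bis(benzyloxy)phenyl]methanone
Conditions: BCl3 (1.1 equiv), CH2Cl2, −78 °C; then H2O
Reagents that add atoms: none
Why: Chelation-controlled ether cleavage, in which BCl3 binds the ketone oxygen and the single benzyloxy oxygen ortho to it in a six-membered chelate and chloride removes only that benzyl group.

Step 13
Reactants: 22 ortho-hydroxy ketone; 23 4-(benzyloxy)benzyl chloride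
Product: 24 {4-(benzyloxy)-2-{[4-(benzyloxy)phenyl]methoxy}-6-[(2R,3R)-2-[4-(benzyloxy)phenyl]-5-bromo-2,3-dihydro-1-benzofuran-3-yl]phenyl}[3,5-bis(benzyloxy)phenyl]methanone
Conditions: K2CO3, n-Bu4NI (cat.), DMF, 50 °C
Reagents that add atoms: none
Why: Williamson ether synthesis on the hydrogen-bonded phenol brings in ring G and the CH2 group that becomes C2 of the outer ring.

Step 14
Reactants: 24 benzyl ether ketone
Product: 25 hydrazone of ketone 24 (C=N–NH2 in place of C=O)
Conditions: N2H4·H2O (excess), AcOH (cat.), n-BuOH, 120 °C, sealed tube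
Reagents that add atoms: hydrazine hydrate, NN.O
Why: Acid-catalysed hydrazone formation is forced by excess reagent and heat because the carbonyl carries two ortho substituents, and no other group of 24 reacts with hydrazine.

Step 15
Reactants: 25 hydrazone
Product: 27 (2R,3R)-2-[4-(benzyloxy)phenyl]-3-{(2S,3R)-6-(benzyloxy)-2-[4-(benzyloxy)phenyl]-3-[3,5-bis(benzyloxy)phenyl]-2,3-dihydro-1-benzofuran-4-yl}-5-bromo-2,3-dihydro-1-benzofuran (outer ring cis), via diaryldiazomethane 26 (not isolated)
Conditions: MnO2, CH2Cl2, 0 °C, filter; Rh2(R-PTAD)4 (1 mol %), CH2Cl2, 0 °C to rt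
Reagents that add atoms: none
Why: MnO2 dehydrogenates the hydrazone to 26, and the chiral Rh(II) donor/donor carbene inserts into the neighbouring O–CH2Ar bond (intramolecular 1,5 C–H insertion), which characteristically gives the cis-2,3-diaryl ring with outer C3 (R) fixed by the catalyst, the only other 1,5 C–H bond (tertiary C2–H of the central ring) being the more hindered site.

Step 16
Reactants: 27 cis outer dihydrobenzofuran
Product: 28 (2R,3R)-2-[4-(benzyloxy)phenyl]-3-{(2R,3R)-6-(benzyloxy)-2-[4-(benzyloxy)phenyl]-3-[3,5-bis(benzyloxy)phenyl]-2,3-dihydro-1-benzofuran-4-yl}-5-bromo-2,3-dihydro-1-benzofuran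
Conditions: TFA, CH2Cl2, 0 °C
Reagents that add atoms: none
Why: Acid-catalysed epimerisation, in which the strained cis ring opens reversibly at O–C2 to a 4-benzyloxybenzylic cation and recloses anti to the C3 aryl group, so only outer C2 changes (S to R) under control of outer C3, while the central ring is already in its stable trans form.

Step 17
Reactants: 29 1,3-bis(benzyloxy)-5-bromobenzene
Product: 30 2,4-bis(benzyloxy)-6-bromobenzaldehyde
Conditions: POCl3, DMF, 0 to 90 °C; then H2O
Reagents that add atoms: N,N-dimethylformamide, CN(C)C=O; water, O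
Why: Vilsmeier–Haack formylation occurs para to one benzyloxy group and ortho to the other, next to bromine rather than at the more crowded position between the two benzyloxy groups.

Step 18
Reactants: 30 2,4-bis(benzyloxy)-6-bromobenzaldehyde
Product: 31 4-(benzyloxy)-2-bromo-6-hydroxybenzaldehyde
Conditions: BCl3 (1.1 equiv), CH2Cl2, −78 °C; then H2O
Reagents that add atoms: none
Why: Chelation-controlled debenzylation removes only the benzyl ether ortho to the aldehyde, whose oxygen shares the boron with the carbonyl oxygen.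

Step 19
Reactants: 31 salicylaldehyde; 29 1,3-bis(benzyloxy)-5-bromobenzene
Product: 33 5-(benzyloxy)-2-{[3,5-bis(benzyloxy)phenyl](hydroxy)methyl}-3-bromophenol (racemic), via aryl Grignard reagent 32 (not isolated)
Conditions: 29, Mg, THF, reflux (2.3 equiv of 32); then 31, THF, 0 °C; aqueous work-up
Reagents that add atoms: none
Why: Grignard 1,2-addition to the aldehyde follows deprotonation of the phenol by the first equivalent, and the new carbinol centre is of no consequence because it is erased in step 22.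

Step 20
Reactants: 33 ortho-hydroxybenzhydrol
Product: 34 5-(benzyloxy)-2-{[3,5-bis(benzyloxy)phenyl](4-methylbenzenesulfonyl)methyl}-3-bromophenol (racemic)
Conditions: p-TolSO2H (1.5 equiv), CH2Cl2, rt
Reagents that add atoms: p-toluenesulfinic acid, Cc1ccc(cc1)S(=O)O
Why: SN1 substitution, in which the sulfinic acid ionises the electron-rich benzhydrol and the sulfinate captures the cation through sulfur to give a storable o-quinone methide precursor.

Step 21
Reactants: 35 quinidine; 36 methyl bromoacetate
Product: 37 N-(2-methoxy-2-oxoethyl)quinidinium bromide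
Conditions: THF, rt
Reagents that add atoms: none
Why: Menshutkin quaternisation takes place at the more basic and accessible quinuclidine nitrogen.

Step 22
Reactants: 34 sulfone; 37 quinidinium salt
Product: 40 methyl (2R,3R)-6-(benzyloxy)-3-[3,5-bis(benzyloxy)phenyl]-4-bromo-2,3-dihydro-1-benzofuran-2-carboxylate, via ammonium ylide 38 (not isolated), via ortho-quinone methide 39 (not isolated)
Conditions: Cs2CO3 (2.5 equiv), CH2Cl2, rt
Reagents that add atoms: none
Why: [4+1] annulation of an in situ o-quinone methide with an ammonium ylide carrying a cinchona alkaloid as chiral leaving group, in which conjugate addition of 38 to 39 sets C3 (R) under the facial bias of the alkaloid and the 5-exo-tet displacement of quinidine by the phenolate gives C2 (R) in the favoured trans ester.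

Step 23
Reactants: 40 4-bromo ester; 41 1-(benzyloxy)-4-ethenylbenzene
Product: 42 methyl (2R,3R)-6-(benzyloxy)-3-[3,5-bis(benzyloxy)phenyl]-4-{(E)-2-[4-(benzyloxy)phenyl]ethenyl}-2,3-dihydro-1-benzofuran-2-carboxylate
Conditions: Pd2(dba)3 (2.5 mol %), P(t-Bu)3·HBF4 (10 mol %), Cy2NMe, 1,4-dioxane, 80 °C
Reagents that add atoms: none
Why: Mizoroki–Heck reaction, in which a bulky electron-rich monophosphine palladium(0) inserts into the hindered C4–Br bond and syn insertion followed by syn β-hydride elimination gives the (E)-stilbene without touching C2 or C3.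

Step 24
Reactants: 42 stilbene ester
Product: 43 methyl (2R,3R)-6-(benzyloxy)-3-[3,5-bis(benzyloxy)phenyl]-4-{(2R,3R)-3-[4-(benzyloxy)phenyl]oxiran-2-yl}-2,3-dihydro-1-benzofuran-2-carboxylate
Conditions: Shi ketone (D-fructose-derived, 30 mol %), Oxone, K2CO3, n-Bu4NHSO4 (cat.), MeCN/DMM/aq. Na2B4O7–EDTA buffer, 0 °C
Reagents that add atoms: potassium peroxymonosulfate (Oxone), [K+].[O-]S(=O)(=O)OO
Why: Shi asymmetric epoxidation, in which the chiral dioxirane transfers oxygen through a spiro transition state and gives the (R,R)-epoxide of trans-stilbenes under reagent control, the basic buffer preserving the acid-labile product.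

Step 25
Reactants: 43 epoxide
Product: 44 methyl (1R,6S,7R,11bR)-4,8,10-tris(benzyloxy)-7-[4-(benzyloxy)phenyl]-6-hydroxy-1,6,7,11b-tetrahydrobenzo[6,7]cyclohepta[1,2,3-cd][1]benzofuran-1-carboxylate
Conditions: BF3·OEt2 (0.2 equiv), CH2Cl2, −78 °C
Reagents that add atoms: none
Why: Intramolecular Friedel–Crafts alkylation by epoxide opening, in which the Lewis acid loosens the C–O bond at the 4-benzyloxybenzylic carbon and the ortho carbon of ring B attacks it from the back (7-endo), so C7 forms with inversion (R), C6 keeps its C–O bond (S) and aryl and hydroxyl come out trans.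

Step 26
Reactants: 44 tetracyclic ester
Product: 45 (1R,6S,7R,11bR)-4,8,10-tris(benzyloxy)-7-[4-(benzyloxy)phenyl]-6-hydroxy-1,6,7,11b-tetrahydrobenzo[6,7]cyclohepta[1,2,3-cd][1]benzofuran-1-carboxylic acid
Conditions: LiOH·H2O, THF/MeOH/H2O, rt; then 1 M HCl
Reagents that add atoms: lithium hydroxide, [Li+].[OH-]
Why: Ester saponification, in which C1 is the only base-labile centre, already has the stable trans arrangement and is reset in step 27 in any case.

Step 27
Reactants: 28 aryl bromide; 45 core acid
Product: 46 nona-O-benzyl ether of the target (all nine phenols benzylated and C6–OH free; core 1R,6S,7R,11bR; central ring 2R,3R; outer ring 2R,3R)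
Conditions: Ir[dF(CF3)ppy]2(dtbbpy)PF6 (2 mol %), NiCl2·glyme (10 mol %), dtbbpy (15 mol %), Cs2CO3 (1.5 equiv), DMF, blue LEDs, rt
Reagents that add atoms: none
Why: Metallaphotoredox decarboxylative arylation of an α-oxy acid, in which the excited iridium complex oxidises the cesium carboxylate, loss of CO2 gives the α-aryloxy C1 radical, and capture by the aryl–nickel species from 28 followed by reductive elimination forms the C1–aryl bond on the face opposite ring B at C11b, so C1 becomes R (trans).

Step 28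
Reactants: 46 nona-O-benzyl ether
Product: 47 CNP0132116.1 (target)
Conditions: H2 (1 atm), 10% Pd/C, EtOAc/MeOH, rt
Reagents that add atoms: none
Why: Catalytic hydrogenolysis cleaves the nine unhindered primary aryl benzyl ethers much faster than the hindered secondary benzylic C–O bonds of the three dihydrobenzofurans and the C6 carbinol, and it touches no stereocentre.

## Compound list

1 | 2-hydroxyphenylacetic acid | OC(=O)Cc1ccccc1O | starting material
2 | 2-(5-bromo-2-hydroxyphenyl)acetic acid | OC(=O)Cc1cc(Br)ccc1O | intermediate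
3 | 2-(5-bromo-2-hydroxyphenyl)-N-methoxy-N-methylacetamide | CON(C)C(=O)Cc1cc(Br)ccc1O | intermediate
4 | 2-[5-bromo-2-(methoxymethoxy)phenyl]-N-methoxy-N-methylacetamide | CON(C)C(=O)Cc1cc(Br)ccc1OCOC | intermediate
5 | 1-(benzyloxy)-4-bromobenzene | Brc1ccc(OCc2ccccc2)cc1 | starting material
6 | [4-(benzyloxy)phenyl]magnesium bromide | Br[Mg]c1ccc(OCc2ccccc2)cc1 | intermediate
7 | 1-[4-(benzyloxy)phenyl]-2-[5-bromo-2-(methoxymethoxy)phenyl]ethan-1-one | O=C(Cc1cc(Br)ccc1OCOC)c1ccc(OCc2ccccc2)cc1 | intermediate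
8 | 3,5-bis(benzyloxy)benzoic acid | OC(=O)c1cc(OCc2ccccc2)cc(OCc2ccccc2)c1 | starting material
9 | 3,5-bis(benzyloxy)benzoyl chloride | ClC(=O)c1cc(OCc2ccccc2)cc(OCc2ccccc2)c1 | intermediate
10 | 1-[3,5-bis(benzyloxy)phenyl]-3-[4-(benzyloxy)phenyl]-2-[5-bromo-2-(methoxymethoxy)phenyl]propane-1,3-dione | O=C(c1ccc(OCc9ccccc9)cc1)C(c1cc(Br)ccc1OCOC)C(=O)c1cc(OCc9ccccc9)cc(OCc9ccccc9)c1 | intermediate
11 | 3,5-bis(benzyloxy)phenol | Oc1cc(OCc2ccccc2)cc(OCc2ccccc2)c1 | starting material
12 | 3,5-bis(benzyloxy)-2-bromophenol | Oc1cc(OCc2ccccc2)cc(OCc2ccccc2)c1Br | intermediate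
13 | [3,5-bis(benzyloxy)-2-bromophenoxy]trimethylsilane | C[Si](C)(C)Oc1cc(OCc2ccccc2)cc(OCc2ccccc2)c1Br | intermediate
14 | [2,4-bis(benzyloxy)-6-(trimethylsilyloxy)phenyl]lithium | [Li]c1c(OCc2ccccc2)cc(OCc2ccccc2)cc1O[Si](C)(C)C | intermediate
15 | lithium 3,5-bis(benzyloxy)-2-(trimethylsilyl)phenolate | [Li+].[O-]c1cc(OCc2ccccc2)cc(OCc2ccccc2)c1[Si](C)(C)C | intermediate
16 | 3,5-bis(benzyloxy)-2-(trimethylsilyl)phenyl trifluoromethanesulfonate | C[Si](C)(C)c1c(OCc2ccccc2)cc(OCc2ccccc2)cc1OS(=O)(=O)C(F)(F)F | intermediate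
17 | 3,5-bis(benzyloxy)benzyne | C1#CC(OCc2ccccc2)=CC(OCc2ccccc2)=C1 | intermediate
18 | cesium benzocyclobutenoxide (four-membered ring made of E1, E6, the former enolate carbon and the former 3,5-bis(benzyloxy)benzoyl carbon) | [Cs+].[O-]C1(c2cc(OCc9ccccc9)cc(OCc9ccccc9)c2)c2c(OCc9ccccc9)cc(OCc9ccccc9)cc2C1(c1cc(Br)ccc1OCOC)C(=O)c1ccc(OCc9ccccc9)cc1 | intermediate
19 | 2-{3,5-bis(benzyloxy)-2-[3,5-bis(benzyloxy)benzoyl]phenyl}-1-[4-(benzyloxy)phenyl]-2-[5-bromo-2-(methoxymethoxy)phenyl]ethan-1-one | O=C(c1ccc(OCc9ccccc9)cc1)C(c1cc(Br)ccc1OCOC)c1cc(OCc9ccccc9)cc(OCc9ccccc9)c1C(=O)c1cc(OCc9ccccc9)cc(OCc9ccccc9)c1 | intermediate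
20 | (1S,2R)-alcohol from 19 | COCOc1ccc(Br)cc1[C@@H](c1cc(OCc9ccccc9)cc(OCc9ccccc9)c1C(=O)c1cc(OCc9ccccc9)cc(OCc9ccccc9)c1)[C@H](O)c1ccc(OCc9ccccc9)cc1 | intermediate
21 | {2,4-bis(benzyloxy)-6-[(2R,3R)-2-[4-(benzyloxy)phenyl]-5-bromo-2,3-dihydro-1-benzofuran-3-yl]phenyl}[3,5-bis(benzyloxy)phenyl]methanone | Brc1ccc2c(c1)[C@@H](c1cc(OCc9ccccc9)cc(OCc9ccccc9)c1C(=O)c1cc(OCc9ccccc9)cc(OCc9ccccc9)c1)[C@H](c1ccc(OCc9ccccc9)cc1)O2 | intermediate
22 | ortho-hydroxy ketone (21 with the benzyl ether ortho to C=O cleaved) | Brc1ccc2c(c1)[C@@H](c1cc(OCc9ccccc9)cc(O)c1C(=O)c1cc(OCc9ccccc9)cc(OCc9ccccc9)c1)[C@H](c1ccc(OCc9ccccc9)cc1)O2 | intermediate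
23 | 4-(benzyloxy)benzyl chloride | ClCc1ccc(OCc2ccccc2)cc1 | starting material
24 | 4-(benzyloxy)benzyl ether of 22 | Brc1ccc2c(c1)[C@@H](c1cc(OCc9ccccc9)cc(OCc3ccc(OCc9ccccc9)cc3)c1C(=O)c1cc(OCc9ccccc9)cc(OCc9ccccc9)c1)[C@H](c1ccc(OCc9ccccc9)cc1)O2 | intermediate
25 | hydrazone of 24 | Brc1ccc2c(c1)[C@@H](c1cc(OCc9ccccc9)cc(OCc3ccc(OCc9ccccc9)cc3)c1C(=NN)c1cc(OCc9ccccc9)cc(OCc9ccccc9)c1)[C@H](c1ccc(OCc9ccccc9)cc1)O2 | intermediate
26 | diaryldiazomethane from 25 | Brc1ccc2c(c1)[C@@H](c1cc(OCc9ccccc9)cc(OCc3ccc(OCc9ccccc9)cc3)c1C(=[N+]=[N-])c1cc(OCc9ccccc9)cc(OCc9ccccc9)c1)[C@H](c1ccc(OCc9ccccc9)cc1)O2 | intermediate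
27 | bis(dihydrobenzofuran) bromide, central 2R,3R, outer 2S,3R (cis) | Brc1ccc2c(c1)[C@@H](c1cc(OCc9ccccc9)cc3c1[C@@H](c1cc(OCc9ccccc9)cc(OCc9ccccc9)c1)[C@@H](c1ccc(OCc9ccccc9)cc1)O3)[C@H](c1ccc(OCc9ccccc9)cc1)O2 | intermediate
28 | bis(dihydrobenzofuran) bromide, central 2R,3R, outer 2R,3R (trans) | Brc1ccc2c(c1)[C@@H](c1cc(OCc9ccccc9)cc3c1[C@@H](c1cc(OCc9ccccc9)cc(OCc9ccccc9)c1)[C@H](c1ccc(OCc9ccccc9)cc1)O3)[C@H](c1ccc(OCc9ccccc9)cc1)O2 | intermediate
29 | 1,3-bis(benzyloxy)-5-bromobenzene | Brc1cc(OCc2ccccc2)cc(OCc2ccccc2)c1 | starting material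
30 | 2,4-bis(benzyloxy)-6-bromobenzaldehyde | O=Cc1c(Br)cc(OCc9ccccc9)cc1OCc9ccccc9 | intermediate
31 | 4-(benzyloxy)-2-bromo-6-hydroxybenzaldehyde | O=Cc1c(Br)cc(OCc9ccccc9)cc1O | intermediate
32 | [3,5-bis(benzyloxy)phenyl]magnesium bromide | Br[Mg]c1cc(OCc9ccccc9)cc(OCc9ccccc9)c1 | intermediate
33 | 5-(benzyloxy)-2-{[3,5-bis(benzyloxy)phenyl](hydroxy)methyl}-3-bromophenol (racemic) | OC(c1cc(OCc9ccccc9)cc(OCc9ccccc9)c1)c1c(Br)cc(OCc9ccccc9)cc1O | intermediate
34 | 5-(benzyloxy)-2-{[3,5-bis(benzyloxy)phenyl](4-methylbenzenesulfonyl)methyl}-3-bromophenol (racemic) | Cc1ccc(cc1)S(=O)(=O)C(c1cc(OCc9ccccc9)cc(OCc9ccccc9)c1)c1c(Br)cc(OCc9ccccc9)cc1O | intermediate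
35 | quinidine | COc1ccc2nccc([C@@H]([C@H]3C[C@@H]4CCN3C[C@@H]4C=C)O)c2c1 | starting material
36 | methyl bromoacetate | COC(=O)CBr | starting material
37 | N-(2-methoxy-2-oxoethyl)quinidinium bromide | COc1ccc2nccc([C@@H]([C@H]3C[C@@H]4CC[N+]3(CC(=O)OC)C[C@@H]4C=C)O)c2c1.[Br-] | intermediate
38 | quinidinium (methoxycarbonyl)methylide | COc1ccc2nccc([C@@H]([C@H]3C[C@@H]4CC[N+]3([CH-]C(=O)OC)C[C@@H]4C=C)O)c2c1 | intermediate
39 | 3-(benzyloxy)-6-{[3,5-bis(benzyloxy)phenyl]methylidene}-5-bromocyclohexa-2,4-dien-1-one | O=C1C=C(OCc9ccccc9)C=C(Br)C1=Cc1cc(OCc9ccccc9)cc(OCc9ccccc9)c1 | intermediate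
40 | methyl (2R,3R)-6-(benzyloxy)-3-[3,5-bis(benzyloxy)phenyl]-4-bromo-2,3-dihydro-1-benzofuran-2-carboxylate | COC(=O)[C@@H]1Oc2cc(OCc9ccccc9)cc(Br)c2[C@H]1c1cc(OCc9ccccc9)cc(OCc9ccccc9)c1 | intermediate
41 | 1-(benzyloxy)-4-ethenylbenzene | C=Cc1ccc(OCc2ccccc2)cc1 | starting material
42 | (E)-stilbene ester, 2R,3R | COC(=O)[C@@H]1Oc2cc(OCc9ccccc9)cc(/C=C/c3ccc(OCc9ccccc9)cc3)c2[C@H]1c1cc(OCc9ccccc9)cc(OCc9ccccc9)c1 | intermediate
43 | (R,R)-epoxide of 42 | COC(=O)[C@@H]1Oc2cc(OCc9ccccc9)cc([C@H]3O[C@@H]3c3ccc(OCc9ccccc9)cc3)c2[C@H]1c1cc(OCc9ccccc9)cc(OCc9ccccc9)c1 | intermediate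
44 | tetracyclic hydroxy ester, 1R,6S,7R,11bR | O(Cc9ccccc9)c1ccc([C@@H]2c3c(OCc9ccccc9)cc(OCc9ccccc9)cc3[C@@H]3c4c(cc(OCc9ccccc9)cc4[C@H]2O)O[C@H]3C(=O)OC)cc1 | intermediate
45 | tetracyclic hydroxy acid (core acid), 1R,6S,7R,11bR | O(Cc9ccccc9)c1ccc([C@@H]2c3c(OCc9ccccc9)cc(OCc9ccccc9)cc3[C@@H]3c4c(cc(OCc9ccccc9)cc4[C@H]2O)O[C@H]3C(=O)O)cc1 | intermediate
46 | nona-O-benzyl ether of the target | O(Cc9ccccc9)c1ccc([C@@H]2c3c(OCc9ccccc9)cc(OCc9ccccc9)cc3[C@@H]3c4c(cc(OCc9ccccc9)cc4[C@H]2O)O[C@H]3c2ccc3c(c2)[C@@H](c2cc(OCc9ccccc9)cc4c2[C@@H](c2cc(OCc9ccccc9)cc(OCc9ccccc9)c2)[C@H](c2ccc(OCc9ccccc9)cc2)O4)[C@H](c2ccc(OCc9ccccc9)cc2)O3)cc1 | intermediate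
47 | CNP0132116.1 | Oc1ccc([C@@H]2c3c(O)cc(O)cc3[C@@H]3c4c(cc(O)cc4[C@H]2O)O[C@H]3c2ccc3c(c2)[C@@H](c2cc(O)cc4c2[C@@H](c2cc(O)cc(O)c2)[C@H](c2ccc(O)cc2)O4)[C@H](c2ccc(O)cc2)O3)cc1 | target

## Step count and risks

Total step count: 28. Longest linear sequence: 15 steps (1–5, 9–16, 27, 28). The aryne precursor (steps 6–8) and the core acid (steps 17–26, nine of them linear) are side branches.

**Step 10 (the labelled step).**
- What may go wrong: equilibration of the methine may be slower than hydride transfer, or the catalyst may not tell the two aryl groups apart. The reduction would then lose its dynamic character and show poor diastereo- and enantioselection. Hydride transfer to the hindered, electron-rich ketone may also be sluggish.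
- Fallback by resolution, using known chemistry: it sets out from 19. NaBH4 in THF/MeOH at 0 °C reduces only the aryl alkyl ketone under Felkin–Anh control to the racemic (1S*,2R*)-alcohol F1. Acylation with (1S)-camphanic chloride (pyridine, DMAP) gives two diastereomeric esters, which are separated by chromatography or crystallisation. The (1S,2R)-camphanate F2 is methanolysed (K2CO3, MeOH), and the route is rejoined at 20. The unwanted ester can be methanolysed, oxidised back to 19 and recycled.

**Step 9 (key step).**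
- What may go wrong: the tertiary, doubly stabilised enolate carbon may be too hindered to add to the aryne. The result would be O-arylation, or proton capture by the aryl anion before the four-membered ring closes. Acyl transfer could also take the 4-benzyloxybenzoyl group.
- Fallback, which inserts first and arylates afterwards: it sets out from 9 and 16. Commercial 4'-(benzyloxy)acetophenone is C-acylated with 9 (LiHMDS) to 1-[3,5-bis(benzyloxy)phenyl]-3-[4-(benzyloxy)phenyl]propane-1,3-dione F3. Its unhindered enolate takes up aryne 17 (CsF, MeCN, 80 °C) to give the ortho-aroyl deoxybenzoin F4. Ring D is then attached by palladium-catalysed ketone α-arylation (Pd2(dba)3, Xantphos, Cs2CO3, toluene, 80 °C) with 4-bromo-2-iodo-1-(methoxymethoxy)benzene F5. F5 is made from 4-bromo-2-iodophenol and MOMCl, and oxidative addition takes its C–I bond. The route is rejoined at 19.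

**Step 15.**
- What may go wrong: the carbene may insert into the electronically activated tertiary C2–H of the central ring, which lies on the same face as ring E. The chiral catalyst may be mismatched with the existing stereocentres. The upstream condensation of step 14 may stall at the di-ortho-substituted carbonyl.
- Fallback, which avoids the carbene: it sets out from 22. NaBH4 gives the ortho-hydroxybenzhydrol F6, and p-toluenesulfinic acid converts it into the sulfone F7. Chloride 23 and tetrahydrothiophene give 1-[4-(benzyloxy)benzyl]tetrahydrothiophenium chloride F8. With Cs2CO3 in MeCN, F7 loses sulfinate to give the ortho-quinone methide F9, and F8 is deprotonated to the benzylic sulfonium ylide F10. Conjugate addition and 5-exo-tet displacement of the sulfide ([4+1] annulation) give the trans outer ring directly. The configuration at outer C3 then rests on the neighbouring central ring, and the diastereomers are separated by chromatography. The route is rejoined at 28, which bypasses steps 13–16.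

## Further compounds

F1 | step 10 | racemic (1S*,2R*)-alcohol (racemate of 20) | COCOc1ccc(Br)cc1[C@@H](c1cc(OCc9ccccc9)cc(OCc9ccccc9)c1C(=O)c1cc(OCc9ccccc9)cc(OCc9ccccc9)c1)[C@H](O)c1ccc(OCc9ccccc9)cc1
F2 | step 10 | (1S,4R)-camphanate of 20 | C[C@@]12CC[C@@](C1(C)C)(OC2=O)C(=O)O[C@H](c3ccc(OCc9ccccc9)cc3)[C@@H](c3cc(Br)ccc3OCOC)c3cc(OCc9ccccc9)cc(OCc9ccccc9)c3C(=O)c3cc(OCc9ccccc9)cc(OCc9ccccc9)c3
F3 | step 9 | 1-[3,5-bis(benzyloxy)phenyl]-3-[4-(benzyloxy)phenyl]propane-1,3-dione | O=C(CC(=O)c1cc(OCc9ccccc9)cc(OCc9ccccc9)c1)c1ccc(OCc9ccccc9)cc1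
F4 | step 9 | 2-{3,5-bis(benzyloxy)-2-[3,5-bis(benzyloxy)benzoyl]phenyl}-1-[4-(benzyloxy)phenyl]ethan-1-one | O=C(Cc1cc(OCc9ccccc9)cc(OCc9ccccc9)c1C(=O)c1cc(OCc9ccccc9)cc(OCc9ccccc9)c1)c1ccc(OCc9ccccc9)cc1
F5 | step 9 | 4-bromo-2-iodo-1-(methoxymethoxy)benzene | COCOc1ccc(Br)cc1I
F6 | step 15 | ortho-hydroxybenzhydrol from 22 (carbinol centre undefined) | Brc1ccc2c(c1)[C@@H](c1cc(OCc9ccccc9)cc(O)c1C(O)c1cc(OCc9ccccc9)cc(OCc9ccccc9)c1)[C@H](c1ccc(OCc9ccccc9)cc1)O2
F7 | step 15 | p-tolyl sulfone from F6 (sulfone-bearing centre undefined) | Brc1ccc2c(c1)[C@@H](c1cc(OCc9ccccc9)cc(O)c1C(c1cc(OCc9ccccc9)cc(OCc9ccccc9)c1)S(=O)(=O)c1ccc(C)cc1)[C@H](c1ccc(OCc9ccccc9)cc1)O2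
F8 | step 15 | 1-[4-(benzyloxy)benzyl]tetrahydrothiophenium chloride | C1CC[S+](C1)Cc1ccc(OCc2ccccc2)cc1.[Cl-]
F9 | step 15 | ortho-quinone methide from F7 | Brc1ccc2c(c1)[C@@H](C1=CC(OCc9ccccc9)=CC(=O)C1=Cc1cc(OCc9ccccc9)cc(OCc9ccccc9)c1)[C@H](c1ccc(OCc9ccccc9)cc1)O2
F10 | step 15 | tetrahydrothiophenium 4-(benzyloxy)benzylide | [CH-](c1ccc(OCc2ccccc2)cc1)[S+]1CCCC1
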